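- I decided to read these flasks on one axis, the logarithm of charge times time (the reduced time of second-order steps); the exchange steps are bimolecular and the equivalents stood fixed across the earlier runs, so that axis was my choice.

| flask | starting complex | incoming ligand | remark | time |
|---|---|---|---|---|
| ash | 32 mM | 1.5 equiv | run made earlier |  |
| maple | 45 mM | 1.5 equiv | run made earlier |  |
| birch | 70 mM | 1.5 equiv | run made earlier |  |
| north | 32 mM | 1.50 equiv (fed, over 25 h) | all else is in the flask from the start; the feed brings no volume worth counting | 2.5 d |
| west | 32 mM (fed, over 25 h) | 1.50 equiv | all else is in the flask from the start; the feed brings no volume worth counting | 2.5 d |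
| south | 32 mM | 1.50 equiv | everything together at the start | 2.5 d |

| run | time / h | complex with two exchanged / % | starting complex / % |
|---|---|---|---|
| ash | 5.00 | 8.0 | 47.6 |
| ash | 10.0 | 15.2 | 38.0 |
| ash | 15.0 | 21.0 | 29.6 |
| ash | 20.0 | 24.3 | 25.3 |
| ash | 25.0 | 25.6 | 25.1 |
| ash | 30.0 | 27.0 | 22.2 |
| ash | 40.0 | 30.1 | 18.4 |
| maple | 2.50 | 5.3 | 56.4 |
| maple | 8.00 | 18.5 | 31.1 |
| maple | 15.0 | 25.1 | 22.9 |
| maple | 20.0 | 29.8 | 19.7 |
| maple | 30.0 | 30.4 | 17.2 |
| maple | 40.0 | 34.0 | 16.6 |
| maple | 50.0 | 36.1 | 13.4 |
| birch | 2.50 | 7.7 | 44.2 |
| birch | 8.00 | 25.6 | 23.1 |
| birch | 15.0 | 32.1 | 19.6 |
| birch | 20.0 | 32.7 | 15.9 |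
| birch | 30.0 | 36.0 | 14.7 |
| birch | 40.0 | 37.3 | 10.1 |
| birch | 50.0 | 40.5 | 10.4 |

(scatter of a reading: 1 percentage point)

1. which flask leads in amount of complex with two exchanged, in percent of the starting complex charged ("all alike" within 1.5 percentage points) (north / west / south / all alike)
2. how much complex with two exchanged is there at the end, in percent of the starting complex charged: north
3. how much complex with two exchanged is there at the end, in percent of the starting complex charged: west
4. how much complex with two exchanged is there at the end, in percent of the starting complex charged: south

- steps thought possible: complex with one exchanged + incoming ligand -> leaving ligand + complex with two exchanged; starting complex + incoming ligand -> leaving ligand + complex with one exchanged; incoming ligand <-> dormant form; complex with two exchanged + incoming ligand -> leaving ligand + complex with three exchanged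

- One pair looked wrong: the ash run held 30.1% of complex with two exchanged after 40.0 h, the birch run 32.7% after 20.0 h, so ash ran twice as long and stood lower.
- Charge times time put the pair in order, for the birch product lay above the ash product by just 0.0389 of a decade.
- Along the maple run, from 8.00 h to 50.0 h, the reading rose by 22 percentage points per decade of charge times time, my points per decade, a reading with its scatter.
- That made the birch lead worth 0.86 points; the two readings differ by 2.6 points, and each scatters by 1 point.
- The axis carries no term for the dormant form, whose step is first order.
- From the maple reading of 34.0% at 40.0 h, the south product lay 0.0280 of a decade higher, so I committed to 34.6% for south.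
- A steady feed counts its charge at half on average over 25 h, which in my reckoning shortened the time to 47.5 h, so I reckoned 32.4% for north and for west alike.
- The forecast named south as leader, with 26% for north, 20% for west and 35% for south, on this ground: “all the ligand meets all the complex before much of it goes dormant”. It differed from my reckoning on the fed flasks, standing lower on north and on west.
- At 2.5 d north gave 31.1%, west 27.6% and south 34.1%, with south ahead.

    complex with one exchanged + incoming ligand → leaving ligand + complex with two exchanged (k = 2.32 L mol⁻¹ h⁻¹)
    starting complex + incoming ligand → leaving ligand + complex with one exchanged (k = 4.63 L mol⁻¹ h⁻¹)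
    incoming ligand ⇌ dormant form (K = 1.61, k = 0.0749 h⁻¹)
    complex with two exchanged + incoming ligand → leaving ligand + complex with three exchanged (k = 0.586 L mol⁻¹ h⁻¹)

- West came in 4.8 points below my figure, so I started from its own 27.6% for the neighbour charged with 19 mM of starting complex. Its equivalents and time were those of west, so its charge times time lay 0.226 of a decade lower, and points per decade gave 22.6%. That neighbour held 20.8% of complex with two exchanged at 2.50 d.

Readings and results were generated by integration from invented constants; noise was put on by code.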